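You have 0.400 M of Z against 0.0800 M of E, 0.200 M of D and 0.40 M of J, so count Z before anything else.

| flask | J | Z | E | D | temperature | remark | time |
|---|---|---|---|---|---|---|---|
| theta | 0.40 M | 0.40 M | 0.080 M | 0.20 M | 20 °C | the very flask that is asked about, followed so far |  |
| epsilon | 0.80 M | 0.40 M | 0.080 M | 0.20 M | 5 °C | run made earlier |  |
| flask | 0.40 M | 0.400 M | 0.0800 M | 0.200 M | 20 °C |  | 5.0 min |

| theta: time / min | theta: X / % | epsilon: time / min | epsilon: X / % |
|---|---|---|---|
| 0.333 | 12.4 | 0.333 | 7.1 |
| 0.667 | 16.6 | 0.833 | 9.8 |
| 1.00 | 20.0 | 2.00 | 15.8 |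
| 2.00 | 25.0 | 3.00 | 16.8 |
| 4.00 | 28.5 | 4.00 | 19.0 |

(readings scatter by 1 percentage point)

- X that was removed still counts
- additions bring no volume worth counting

- Monday's: at 5.0 min take out 90 % of the X then present, then wait 5.0 min
- Friday's: change nothing and wait 5.0 min more
- Tuesday's: at 5.0 min add Z, 100 % of the amount charged, then wait 5.0 min
- Thursday's: at 5.0 min raise the temperature by 15 K, then wait 5.0 min

1. X, in percent of the J first charged, at 5.0 min
2. the remedy with the largest gain of X, or "none" below 2 percentage points (Monday's / Friday's / Tuesday's / Thursday's / none)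
3. X present, with what was taken out counted in, in percent of the J first charged, after Tuesday's
4. X present, with what was taken out counted in, in percent of the J first charged, after Thursday's

Read the theta table down its column: X gains 12.4 % in the first 0.333 min, but 3.5 percentage points between 2.00 min and 4.00 min, so something is running out. My guess is Z, one per substrate, with E and D served ahead of J. Then take the spare Z, defined as cZ − cE − cD: 0.120 M. Against cJ that is a ceiling of 30.0 % X, and the last theta reading, 28.5 %, sits just under it.

Now the epsilon column, with the same spare against 0.80 M of J: the budget says 15.0 %, the last reading says 19.0 %. That is 4 points over, so the spare is no wall. I read it as a correction: with twice the J, at a colder 5 °C, J took some Z ahead of E and D.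

My reckoning for your flask is therefore about 30.0 % at 5.0 min. Friday's, Monday's and Thursday's add no Z, so each should stay near that ceiling. Tuesday's adds 0.400 M of fresh Z, and with E and D served by then, as I count it, that is more than the 0.280 M of J I expect left at 5.0 min. Choose Tuesday's, with up to 70 points open.

The forecast gave 30 % now, Tuesday's as best, 42 % after Tuesday's and 37 % after Thursday's, in its words “Doubling the charge roughly doubles the rate”.

The flask gives 28.9 % now and Tuesday's as best, with a gain of 36 points, against 0.91 points, 0.8 points and 0.78 points for Monday's, Friday's and Thursday's. X reaches 65.1 % after Tuesday's and 29.7 % after Thursday's.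

    J + Z → X (k = 0.0237 M⁻¹ s⁻¹, Ea = 44.0 kJ mol⁻¹)
    E + Z → G (k = 0.253 M⁻¹ s⁻¹, Ea = 50.0 kJ mol⁻¹)
    D + Z → Q (k = 0.203 M⁻¹ s⁻¹, Ea = 55.0 kJ mol⁻¹)
    Z + X → L (k = 0.00523 M⁻¹ s⁻¹, Ea = 55.0 kJ mol⁻¹)
    (constants at 20 °C)

In this flask, E + Z was half done by 0.141 min, earlier than J + Z at 0.552 min, and at 2.50 min E stood at 3.44 % and D at 6.69 % of their own charges, with X at 26.1 %. Then X crept on while Z, the limiting reagent, fell to 1.3 % at 5.00 min, and at 50.0 min X stood at 29.8 %, level with the spare share of 30.0 %. In the flask with 0.68 M of Z, the spare is 0.400 M, or 100 % of the J, and at 5.00 min it held X 60.5 %, L 10.7 %, J 28.8 % and still Z 11 %.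

The readings were computed for substances that don't exist.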